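The numbers are those of an exercise; no experiment stands behind them.

Decide the next change to this flask before reckoning its yield. D dimerises, and it also takes up X, a gas dissolving from L held at constant pressure.

D 10 mM; L 0.73 mM (held); time 30 s

* amount of D.X at 30 s, in percent of the D charged
* the change that raises the amount of D.X at 30 s, in percent of the D charged most ("none" if none brings more than 2 percentage points) (ochre / blue / none)
* amount of D.X at 30 s, in percent of the D charged, after blue

- ochre: doubling the saturation concentration of L, all else as stated
- blue: doubling the transfer coefficient of step 2, all else as stated

- percent here means D units held: one D2 counts as two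
- for a step with 2 of a species take k times the square, and two of it per event
- at the start none of X is dissolved
- run time (flask): 30 s

I treated capture as the small correction to dimerisation. Transfer refills X at 0.95 s⁻¹ while D draws it down, so with [D] taken at half the charge, I set [X] at 0.669 mM. Multiplying by the rate constant 16 M⁻¹ s⁻¹ gave the capture constant, the pseudo-first-order rate at which any one D is taken up: 0.0107 s⁻¹. That is slower than the opening dimerisation rate per D, 0.0400 s⁻¹.

Dimerisation has a first half-life of 25.0 s. Capture and the small loss to J shorten the time D effectively has, from 30 s to 25.5 s. Integrating the capture constant over the falling [D] gave 18.8% of the charge. X starts empty, though, and that lag cost 1.13%, so I committed to 17.7%.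

The same reckoning served the decision. Blue lifts the capture constant to 0.0112 s⁻¹ and cuts the lag to 0.589%, giving 18.9%. Ochre doubles the constant and gives 31.5%, which is more. I chose ochre.

The forecast gave 17.7%, 18.7% after blue, and ochre: “Ochre nearly doubles X, so it is best.”

The simulation gave 17.6%, and 18.9% after blue. Its choice was ochre, which gained 14 percentage points against 1.2 points for blue.

    2 D → D2 (k1 = 2.0 M⁻¹ s⁻¹)
    L ⇌ X, rate k2*(csat - [X]) (k2 = 0.95 s⁻¹, csat = 0.73 mM)
    X → G (k3 = 0.0070 s⁻¹)
    D → J (k4 = 5.5 × 10⁻⁴ s⁻¹)
    D + X → D.X (k5 = 16 M⁻¹ s⁻¹)

D.X in this flask stood at 17.6% at 30 s because the loss of 2 D to D2 and the hour of the reading acted together, each only a part of the reason: with that loss struck out the flask reached 25.3%, and read at 300 s it held 39.3%. At 30 s, with 36% of the charged D left, my dimerisation rate per D for this flask was 0.0142 s⁻¹, still faster than the capture constant of 0.0107 s⁻¹. Carried unchanged to the same flask read at 12 s, it gives 8.79%, and that flask held 8.68%.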